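**Plan**

Prostanoid numbering is used: ring = C8 (alkylidene carbon), C9 (C=O), C10 (C–Br), C11 (=CH), C12 (carbinol); ester chain C1–C7; octenyl chain C13–C20.
Retrosynthesis cuts C7=C8 (aldol condensation with a (Z)-enal), then C14=C15 (Wittig), then C10–Br, and last the ring at C11–C12 and C8–C9 in one event.
Enabling feature: the ring is a 4-hydroxycyclopent-2-enone. C12 and C8 are the carbonyl and methyl carbons of a methyl ketone. C9–C10–C11 is an acryloyl unit that must be an acyl electrophile at C9 and then a carbanion at C11, which an acryloylsilane delivers through a Brook rearrangement.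
Forward: acylsilane 6 (C9–C11, phenylthio helper on C11) and methyl ketone 9 (C8, C12–C14) give cyclopentenol 13 by [3+2] annulation. Its silyl enol ether marks C10 for bromination, and loss of the sulfur helper gives bromo enone 16. The dioxolane is then cut to the C14 aldehyde, the octenyl chain is made by Wittig reaction, and the ester chain is joined at C8 by aldol condensation.
Stereochemistry: C12 is set in the annulation under control of the dioxolane centre C14 (chiral pool), which is then destroyed by glycol cleavage; the C12 epimers are diastereomers and separable. 14Z and 5Z come from Z-selective Wittig reactions, 7E from the E1cB dehydration.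

Key step: step 4

Assumption: ring closure in step 4 is taken to follow the lithium-chelate (1,3-anti) model, which makes the (4R)-dioxolane ester 7 (taken as purchasable, as is its enantiomer) the right choice; if the sense were opposite, the enantiomer of 7 would be used with the route unchanged.

**Route**

Step 1
Reactants: 1 methoxyallene (1-methoxypropa-1,2-diene)
Product: 3 tert-butyl(1-methoxypropa-1,2-dien-1-yl)dimethylsilane, via 1-lithio-1-methoxyallene 2 (not isolated)
Conditions: n-BuLi, THF, −78 °C; then TBSCl, −78 °C to rt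
Reagents that add atoms: tert-butyldimethylsilyl chloride, CC(C)(C)[Si](C)(C)Cl
Why: Methoxyallene is deprotonated at the oxygen-bearing carbon and the allenyllithium is silylated there (α-lithiation/silylation of an alkoxyallene); no stereocentre is formed.

Step 2
Reactants: 3 tert-butyl(1-methoxypropa-1,2-dien-1-yl)dimethylsilane
Product: 6 (2E)-1-[tert-butyl(dimethyl)silyl]-3-(phenylsulfanyl)prop-2-en-1-one, via 3-lithioallene 4 (not isolated), via sulfanylallene 5 (not isolated)
Conditions: n-BuLi, THF, −78 °C; PhSSPh, −78 °C; then 1 M HCl, THF, 0 °C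
Reagents that add atoms: diphenyl disulfide, c1ccc(SSc2ccccc2)cc1; water, O
Why: The 1-silyl-1-alkoxyallene is lithiated at the terminal carbon, sulfenylated there, and hydrolysis of the methyl enol ether (protonation at the central allene carbon) should give the push–pull acylsilane as the conjugated E isomer (alkoxyallene route to α,β-unsaturated acylsilanes).

Step 3
Reactants: 7 methyl 2-[(4R)-2,2-dimethyl-1,3-dioxolan-4-yl]acetate
Product: 9 1-[(4R)-2,2-dimethyl-1,3-dioxolan-4-yl]propan-2-one, via Weinreb amide 8 (not isolated)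
Conditions: MeNH(OMe)·HCl, iPrMgCl, THF, −20 °C; then MeMgBr, 0 °C; aq NH4Cl
Reagents that add atoms: methylmagnesium bromide, C[Mg]Br
Why: The chloromagnesium amide of N,O-dimethylhydroxylamine converts the ester into the Weinreb amide in the flask, whose chelated adduct with MeMgBr stops at the ketone stage, and the dioxolane stereocentre (not α to the carbonyl) is untouched.

Step 4
Reactants: 9 1-[(4R)-2,2-dimethyl-1,3-dioxolan-4-yl]propan-2-one; 6 (2E)-1-[tert-butyl(dimethyl)silyl]-3-(phenylsulfanyl)prop-2-en-1-one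
Product: 13 (1S,2R)-4-[(tert-butyldimethylsilyl)oxy]-1-{[(4R)-2,2-dimethyl-1,3-dioxolan-4-yl]methyl}-2-(phenylsulfanyl)cyclopent-3-en-1-ol, via lithium enolate 10 (not isolated), via silyl carbinolate 11 (not isolated), via siloxyallyllithium 12 (not isolated)
Conditions: LiN(iPr)2, THF, −80 °C; then 6, −80 to −30 °C; AcOH quench
Reagents that add atoms: none
Why: The enolate carbon C8 adds to the acylsilane carbonyl C9 (first bond), the α-silyl alkoxide undergoes a [1,2]-Brook shift of silicon from carbon to oxygen because the resulting carbanion is an allyl anion stabilised by the phenylthio group, and the γ-terminus C11 of this 1-siloxy-3-(phenylthio)allyl anion adds to the ketone carbon C12 (second bond), leaving a regiodefined silyl enol ether at C9=C10. The closest known reaction type is the Brook-rearrangement-mediated [3+2] annulation of β-heteroatom-substituted acryloylsilanes with lithium enolates of alkyl methyl ketones, which gives 4-siloxycyclopent-3-enols. The ring closes by 5-exo-trig attack of C11 on the C12=O group. C12 should be set under control of the dioxolane centre C14 through a six-membered lithium chelate (ketone oxygen and dioxolane oxygen) with attack anti to the C14 substituent, while C11 follows C12 through internal lithium coordination (PhS cis to the alkoxide) and is only a helper centre erased in step 5. The step needs kinetic enolisation at the methyl group (amide base at −80 °C), 1,2- rather than 1,4-addition to 6 (secured by the push–pull β-phenylthio group and the high carbonyl reactivity of acylsilanes), and γ- rather than α-attack of the allyl anion (five- rather than three-membered ring).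

Step 5
Reactants: 13 (1S,2R)-4-[(tert-butyldimethylsilyl)oxy]-1-{[(4R)-2,2-dimethyl-1,3-dioxolan-4-yl]methyl}-2-(phenylsulfanyl)cyclopent-3-en-1-ol
Product: 16 (4S)-2-bromo-4-{[(4R)-2,2-dimethyl-1,3-dioxolan-4-yl]methyl}-4-hydroxycyclopent-2-en-1-one, via allyl sulfoxide 14 (not isolated), via bromo sulfinyl ketone 15 (not isolated)
Conditions: mCPBA (1.0 equiv), NaHCO3, CH2Cl2, −78 °C; then NBS, −78 to 0 °C; then Et3N, 0 °C
Reagents that add atoms: N-bromosuccinimide, O=C1CCC(=O)N1Br
Why: The sulfide should be oxidised much faster than the silyl enol ether at −78 °C, NBS then brominates the enol ether regiospecifically at C10 (the position fixed by the Brook step), and Et3N triggers E1cB loss of benzenesulfenate from C11 through the C10 enolate (sulfoxide β-elimination), which erases the helper centre C11; the minor C12 epimer, a diastereomer, is removed here by chromatography.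

Step 6
Reactants: 16 (4S)-2-bromo-4-{[(4R)-2,2-dimethyl-1,3-dioxolan-4-yl]methyl}-4-hydroxycyclopent-2-en-1-one
Product: 17 2-[(1S)-3-bromo-1-hydroxy-4-oxocyclopent-2-en-1-yl]acetaldehyde
Conditions: H5IO6, EtOAc, rt
Reagents that add atoms: none
Why: Periodic acid in ethyl acetate hydrolyses the terminal acetonide and cleaves the liberated 1,2-diol in one operation (glycol cleavage), excising the controller centre C14 as the aldehyde without touching the bromo enone or C12.

Step 7
Reactants: 17 2-[(1S)-3-bromo-1-hydroxy-4-oxocyclopent-2-en-1-yl]acetaldehyde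
Product: 18 2-{(1S)-3-bromo-4-oxo-1-[(trimethylsilyl)oxy]cyclopent-2-en-1-yl}acetaldehyde
Conditions: 1-(trimethylsilyl)imidazole, CH2Cl2, rt
Reagents that add atoms: 1-(trimethylsilyl)imidazole, C[Si](C)(C)n1ccnc1
Why: The reagent silylates the tertiary alcohol under neutral conditions that leave the aldehyde alone, which blocks retro-aldol and alkoxide chemistry in the basic steps that follow.

Step 8
Reactants: 18 2-{(1S)-3-bromo-4-oxo-1-[(trimethylsilyl)oxy]cyclopent-2-en-1-yl}acetaldehyde; 19 hexyltriphenylphosphonium bromide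
Product: 21 (4S)-2-bromo-4-[(2Z)-oct-2-en-1-yl]-4-[(trimethylsilyl)oxy]cyclopent-2-en-1-one, via hexylidene ylide 20 (not isolated)
Conditions: 19, NaN(SiMe3)2, THF, 0 °C; then 18, −78 to −20 °C
Reagents that add atoms: none
Why: A salt-free unstabilised ylide should add to the aldehyde at −78 °C much faster than to the hindered enone and collapse through the cis-oxaphosphetane to the 14Z alkene (Z-selective Wittig reaction).

Step 9
Reactants: 22 (4-carboxybutyl)triphenylphosphonium bromide; 23 (tert-butyldimethylsilyloxy)acetaldehyde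
Product: 25 (5Z)-7-[(tert-butyldimethylsilyl)oxy]hept-5-enoic acid, via carboxylate ylide 24 (not isolated)
Conditions: 22, NaN(SiMe3)2 (2 equiv), THF, 0 °C; then 23, −78 °C to rt; aq HCl to pH 4
Reagents that add atoms: none
Why: The unstabilised carboxylate ylide and the α-silyloxy aldehyde should give the 5Z alkene under kinetic, salt-free conditions (Z-selective Wittig reaction of the kind used for prostaglandin upper chains).

Step 10
Reactants: 25 (5Z)-7-[(tert-butyldimethylsilyl)oxy]hept-5-enoic acid
Product: 26 methyl (5Z)-7-hydroxyhept-5-enoate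
Conditions: AcCl (0.3 equiv), MeOH, 0 °C to rt
Reagents that add atoms: methanol, CO
Why: Methanolic HCl generated from AcCl esterifies the acid (Fischer esterification) and cleaves the primary silyl ether in the same flask, leaving the isolated Z alkene unchanged.

Step 11
Reactants: 26 methyl (5Z)-7-hydroxyhept-5-enoate
Product: 27 methyl (5Z)-7-oxohept-5-enoate
Conditions: Dess–Martin periodinane, NaHCO3, CH2Cl2, 0 °C; used at once
Reagents that add atoms: none
Why: Buffered Dess–Martin oxidation of the (Z)-allylic alcohol is neutral and fast at 0 °C, so the (Z)-enal should form without isomerisation.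

Step 12
Reactants: 21 (4S)-2-bromo-4-[(2Z)-oct-2-en-1-yl]-4-[(trimethylsilyl)oxy]cyclopent-2-en-1-one; 27 methyl (5Z)-7-oxohept-5-enoate
Product: 29 methyl (5Z)-7-{(5S)-3-bromo-2-oxo-5-[(2Z)-oct-2-en-1-yl]-5-[(trimethylsilyl)oxy]cyclopent-3-en-1-yl}-7-hydroxyhept-5-enoate, via lithium dienolate 28 (not isolated)
Conditions: LiN(iPr)2, THF, −78 °C; then 27, −78 °C; AcOH quench
Reagents that add atoms: none
Why: C8 carries the only enolisable hydrogens of 21, so the amide base gives the cross-conjugated lithium dienolate, which should add 1,2 to the (Z)-enal at −78 °C before β-elimination of the silyloxy group or enal isomerisation can compete (directed aldol addition; the new centres C7 and C8 form as a mixture that is erased in step 13).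

Step 13
Reactants: 29 methyl (5Z)-7-{(5S)-3-bromo-2-oxo-5-[(2Z)-oct-2-en-1-yl]-5-[(trimethylsilyl)oxy]cyclopent-3-en-1-yl}-7-hydroxyhept-5-enoate
Product: 31 methyl (5Z,7E)-7-{(5R)-3-bromo-2-oxo-5-[(2Z)-oct-2-en-1-yl]-5-[(trimethylsilyl)oxy]cyclopent-3-en-1-ylidene}hept-5-enoate, via mesylate 30 (not isolated)
Conditions: MsCl, Et3N, CH2Cl2, −20 °C; then DBU, 0 °C to rt
Reagents that add atoms: none
Why: Mesylation of the aldol hydroxyl and DBU-induced E1cB elimination through the C8 enolate should give the conjugated 7E alkylidene ketone as the thermodynamically preferred isomer (C6 anti to the C9 carbonyl), while the 5Z alkene and C12 are not involved; any 7Z isomer is removed by chromatography.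

Step 14
Reactants: 31 methyl (5Z,7E)-7-{(5R)-3-bromo-2-oxo-5-[(2Z)-oct-2-en-1-yl]-5-[(trimethylsilyl)oxy]cyclopent-3-en-1-ylidene}hept-5-enoate
Product: 32 bromovulone I, methyl (5Z,7E)-7-{(5R)-3-bromo-5-hydroxy-2-oxo-5-[(2Z)-oct-2-en-1-yl]cyclopent-3-en-1-ylidene}hept-5-enoate
Conditions: AcOH/THF/H2O (3:1:1), rt
Reagents that add atoms: none
Why: Aqueous acetic acid cleaves the tertiary trimethylsilyl ether without affecting the dienone, the vinyl bromide, the ester or the Z alkenes, and releases the (12R)-carbinol with the configuration fixed in step 4.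

**Compound list**

1 | methoxyallene (1-methoxypropa-1,2-diene) | COC=C=C | starting material
2 | 1-lithio-1-methoxyallene | [Li]C(OC)=C=C | intermediate
3 | tert-butyl(1-methoxypropa-1,2-dien-1-yl)dimethylsilane | COC(=C=C)[Si](C)(C)C(C)(C)C | intermediate
4 | tert-butyl(3-lithio-1-methoxypropa-1,2-dien-1-yl)dimethylsilane | [Li]C=C=C(OC)[Si](C)(C)C(C)(C)C | intermediate
5 | tert-butyl[1-methoxy-3-(phenylsulfanyl)propa-1,2-dien-1-yl]dimethylsilane (racemic allene) | COC(=C=CSc1ccccc1)[Si](C)(C)C(C)(C)C | intermediate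
6 | (2E)-1-[tert-butyl(dimethyl)silyl]-3-(phenylsulfanyl)prop-2-en-1-one | O=C(/C=C/Sc1ccccc1)[Si](C)(C)C(C)(C)C | intermediate
7 | methyl 2-[(4R)-2,2-dimethyl-1,3-dioxolan-4-yl]acetate | COC(=O)C[C@@H]1COC(C)(C)O1 | starting material
8 | 2-[(4R)-2,2-dimethyl-1,3-dioxolan-4-yl]-N-methoxy-N-methylacetamide | CON(C)C(=O)C[C@@H]1COC(C)(C)O1 | intermediate
9 | 1-[(4R)-2,2-dimethyl-1,3-dioxolan-4-yl]propan-2-one | CC(=O)C[C@@H]1COC(C)(C)O1 | intermediate
10 | lithium enolate of 9 (methyl side) | [Li+].[O-]C(=C)C[C@@H]1COC(C)(C)O1 | intermediate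
11 | lithium α-silyl alkoxide from 1,2-addition of 10 to 6 (carbinol epimers) | [Li+].[O-]C(/C=C/Sc1ccccc1)(CC(=O)C[C@@H]1COC(C)(C)O1)[Si](C)(C)C(C)(C)C | intermediate
12 | 1-(phenylsulfanyl)-3-siloxyallyllithium formed by the Brook shift | [Li]C(Sc1ccccc1)C=C(O[Si](C)(C)C(C)(C)C)CC(=O)C[C@@H]1COC(C)(C)O1 | intermediate
13 | (1S,2R)-4-[(tert-butyldimethylsilyl)oxy]-1-{[(4R)-2,2-dimethyl-1,3-dioxolan-4-yl]methyl}-2-(phenylsulfanyl)cyclopent-3-en-1-ol | CC1(C)OC[C@@H](C[C@@]2(O)[C@H](Sc3ccccc3)C=C(O[Si](C)(C)C(C)(C)C)C2)O1 | intermediate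
14 | (1S,2R)-4-[(tert-butyldimethylsilyl)oxy]-1-{[(4R)-2,2-dimethyl-1,3-dioxolan-4-yl]methyl}-2-(phenylsulfinyl)cyclopent-3-en-1-ol (sulfur epimers) | CC1(C)OC[C@@H](C[C@@]2(O)[C@H](S(=O)c3ccccc3)C=C(O[Si](C)(C)C(C)(C)C)C2)O1 | intermediate
15 | (3S,4S)-2-bromo-4-{[(4R)-2,2-dimethyl-1,3-dioxolan-4-yl]methyl}-4-hydroxy-3-(phenylsulfinyl)cyclopentan-1-one (C2 and sulfur epimers) | CC1(C)OC[C@@H](C[C@@]2(O)[C@H](S(=O)c3ccccc3)C(Br)C(=O)C2)O1 | intermediate
16 | (4S)-2-bromo-4-{[(4R)-2,2-dimethyl-1,3-dioxolan-4-yl]methyl}-4-hydroxycyclopent-2-en-1-one | CC1(C)OC[C@@H](C[C@@]2(O)C=C(Br)C(=O)C2)O1 | intermediate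
17 | 2-[(1S)-3-bromo-1-hydroxy-4-oxocyclopent-2-en-1-yl]acetaldehyde | O=CC[C@@]1(O)C=C(Br)C(=O)C1 | intermediate
18 | 2-{(1S)-3-bromo-4-oxo-1-[(trimethylsilyl)oxy]cyclopent-2-en-1-yl}acetaldehyde | O=CC[C@@]1(O[Si](C)(C)C)C=C(Br)C(=O)C1 | intermediate
19 | hexyltriphenylphosphonium bromide | CCCCCC[P+](c1ccccc1)(c1ccccc1)c1ccccc1.[Br-] | starting material
20 | hexylidenetriphenylphosphorane | CCCCCC=P(c1ccccc1)(c1ccccc1)c1ccccc1 | intermediate
21 | (4S)-2-bromo-4-[(2Z)-oct-2-en-1-yl]-4-[(trimethylsilyl)oxy]cyclopent-2-en-1-one | CCCCC/C=C\C[C@@]1(O[Si](C)(C)C)C=C(Br)C(=O)C1 | intermediate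
22 | (4-carboxybutyl)triphenylphosphonium bromide | OC(=O)CCCC[P+](c1ccccc1)(c1ccccc1)c1ccccc1.[Br-] | starting material
23 | (tert-butyldimethylsilyloxy)acetaldehyde | O=CCO[Si](C)(C)C(C)(C)C | starting material
24 | sodium 5-(triphenylphosphoranylidene)pentanoate | [Na+].[O-]C(=O)CCCC=P(c1ccccc1)(c1ccccc1)c1ccccc1 | intermediate
25 | (5Z)-7-[(tert-butyldimethylsilyl)oxy]hept-5-enoic acid | OC(=O)CCC/C=C\CO[Si](C)(C)C(C)(C)C | intermediate
26 | methyl (5Z)-7-hydroxyhept-5-enoate | COC(=O)CCC/C=C\CO | intermediate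
27 | methyl (5Z)-7-oxohept-5-enoate | COC(=O)CCC/C=C\C=O | intermediate
28 | lithium dienolate of 21 (C8=C9) | CCCCC/C=C\C[C@@]1(O[Si](C)(C)C)C=C(Br)C([O-])=C1.[Li+] | intermediate
29 | methyl (5Z)-7-{(5S)-3-bromo-2-oxo-5-[(2Z)-oct-2-en-1-yl]-5-[(trimethylsilyl)oxy]cyclopent-3-en-1-yl}-7-hydroxyhept-5-enoate (C7 and C8 epimers) | CCCCC/C=C\C[C@@]1(O[Si](C)(C)C)C=C(Br)C(=O)C1C(O)/C=C\CCCC(=O)OC | intermediate
30 | mesylate of 29 | CCCCC/C=C\C[C@@]1(O[Si](C)(C)C)C=C(Br)C(=O)C1C(OS(C)(=O)=O)/C=C\CCCC(=O)OC | intermediate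
31 | methyl (5Z,7E)-7-{(5R)-3-bromo-2-oxo-5-[(2Z)-oct-2-en-1-yl]-5-[(trimethylsilyl)oxy]cyclopent-3-en-1-ylidene}hept-5-enoate | CCCCC/C=C\C[C@@]1(O[Si](C)(C)C)C=C(Br)C(=O)/C1=C/C=C\CCCC(=O)OC | intermediate
32 | bromovulone I, methyl (5Z,7E)-7-{(5R)-3-bromo-5-hydroxy-2-oxo-5-[(2Z)-oct-2-en-1-yl]cyclopent-3-en-1-ylidene}hept-5-enoate (12R in prostanoid numbering) | CCCCC/C=C\C[C@@]1(O)C=C(Br)C(=O)/C1=C/C=C\CCCC(=O)OC | target

**Step count and risks**

Total steps: 14. Longest linear sequence: 10 steps (1, 2, 4, 5, 6, 7, 8, 12, 13, 14).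

Steps most likely to fail:

1. Step 4. What may go wrong: after the Brook shift the allyl anion may be quenched by proton transfer from the C13 methylene before it reaches the ketone, and the remote C14 centre may discriminate the two ketone faces only weakly, so that much material ends as the unwanted C12 epimer. Fallback (stepwise ring construction by aldol addition, Grignard addition and ring-closing metathesis; sets out from 9, returns at 16): the lithium enolate of 9 is added to acrolein (THF, −78 °C) to give the aldol 1-[(4R)-2,2-dimethyl-1,3-dioxolan-4-yl]-4-hydroxyhex-5-en-2-one F1. Vinylmagnesium bromide (excess, THF, −78 °C), held by the magnesium aldolate chelate, adds to the ketone and gives the divinyl diol F2. Ring-closing metathesis with the second-generation Grubbs catalyst RuCl2(=CHPh)(PCy3)(H2IMes) in CH2Cl2 closes the cyclopentene diol F3. MnO2 oxidises the secondary allylic carbinol to the hydroxy enone F4, where the C12 epimers are separated. Br2 (CH2Cl2, 0 °C) gives the dibromide F5, and Et3N eliminates HBr to give 16.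

2. Step 5. What may go wrong: loss of chemoselectivity in the telescoped sequence, namely peracid attack on the silyl enol ether, [2,3]-shift of the allyl sulfoxide before bromination, or bromination at sulfur instead of C10. Fallback (separate the events and brominate the enone in the classical way; sets out from 13, returns at 16): HF·pyridine (THF/pyridine, 0 °C) hydrolyses only the silyl enol ether to the β-(phenylsulfanyl) ketone F6. mCPBA (CH2Cl2, −78 °C) gives the β-sulfinyl ketone F7, which loses benzenesulfenic acid on warming over NaHCO3 and gives the hydroxy enone F4 already met in the fallback for step 4. Bromine addition to the dibromide F5 and elimination with Et3N then give 16.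

3. Step 8. What may go wrong: conjugate addition of the ylide to the bromo enone, or deprotonation at C8 followed by β-elimination of the silyloxy group, in competition with olefination. Fallback (mask the enone as its allylic alcohol and olefinate a lactol; sets out from 16, returns at 21): NaBH4/CeCl3·7H2O (MeOH, −78 °C, Luche reduction) gives the bromo cyclopentene diol F8. H5IO6 (EtOAc) gives the hydroxy aldehyde F9, which should rest largely as its bicyclic lactol when the ring carbinol and the side chain are cis. Excess ylide 20 (THF, −78 °C to rt) opens the lactol and gives the (Z)-octenyl diol F10. MnO2 (CH2Cl2) oxidises only the secondary allylic carbinol to the hydroxy enone F11, and 1-(trimethylsilyl)imidazole gives 21.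

**Further compounds**

F1 | step 4 | 1-[(4R)-2,2-dimethyl-1,3-dioxolan-4-yl]-4-hydroxyhex-5-en-2-one (C4 epimers) | C=CC(O)CC(=O)C[C@@H]1COC(C)(C)O1
F2 | step 4 | (3R)-3-{[(4R)-2,2-dimethyl-1,3-dioxolan-4-yl]methyl}hepta-1,6-diene-3,5-diol (C5 epimers) | CC1(C)OC[C@@H](C[C@@](O)(C=C)CC(O)C=C)O1
F3 | step 4 | (1R)-1-{[(4R)-2,2-dimethyl-1,3-dioxolan-4-yl]methyl}cyclopent-2-ene-1,4-diol (C4 epimers) | CC1(C)OC[C@@H](C[C@@]2(O)C=CC(O)C2)O1
F4 | step 4 | (4S)-4-{[(4R)-2,2-dimethyl-1,3-dioxolan-4-yl]methyl}-4-hydroxycyclopent-2-en-1-one | CC1(C)OC[C@@H](C[C@@]2(O)C=CC(=O)C2)O1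
F5 | step 4 | (4S)-2,3-dibromo-4-{[(4R)-2,2-dimethyl-1,3-dioxolan-4-yl]methyl}-4-hydroxycyclopentan-1-one (C2 and C3 epimers) | CC1(C)OC[C@@H](C[C@@]2(O)C(Br)C(Br)C(=O)C2)O1
F6 | step 5 | (3R,4S)-4-{[(4R)-2,2-dimethyl-1,3-dioxolan-4-yl]methyl}-4-hydroxy-3-(phenylsulfanyl)cyclopentan-1-one | CC1(C)OC[C@@H](C[C@@]2(O)[C@H](Sc3ccccc3)CC(=O)C2)O1
F7 | step 5 | (3R,4S)-4-{[(4R)-2,2-dimethyl-1,3-dioxolan-4-yl]methyl}-4-hydroxy-3-(phenylsulfinyl)cyclopentan-1-one (sulfur epimers) | CC1(C)OC[C@@H](C[C@@]2(O)[C@H](S(=O)c3ccccc3)CC(=O)C2)O1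
F8 | step 8 | (4R)-2-bromo-4-{[(4R)-2,2-dimethyl-1,3-dioxolan-4-yl]methyl}cyclopent-2-ene-1,4-diol (C1 epimers) | CC1(C)OC[C@@H](C[C@@]2(O)C=C(Br)C(O)C2)O1
F9 | step 8 | 2-[(1R)-3-bromo-1,4-dihydroxycyclopent-2-en-1-yl]acetaldehyde (open form of the lactol; C4 epimers) | O=CC[C@@]1(O)C=C(Br)C(O)C1
F10 | step 8 | (4S)-2-bromo-4-[(2Z)-oct-2-en-1-yl]cyclopent-2-ene-1,4-diol (C1 epimers) | CCCCC/C=C\C[C@@]1(O)C=C(Br)C(O)C1
F11 | step 8 | (4S)-2-bromo-4-hydroxy-4-[(2Z)-oct-2-en-1-yl]cyclopent-2-en-1-one | CCCCC/C=C\C[C@@]1(O)C=C(Br)C(=O)C1
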